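Germacrane numbering is used for positions throughout: ring C1–C10, C14 on C10, C15 on C4, lactone carbons C11–C13 on C7, ester on O8. Target 43 is (6R,7R,8S), with a ring-cis C1=C10 and a ring-trans C4=C5 alkene.

## The problem

Target 43 is a ten-membered carbocycle fused trans at C6–C7 to an α-methylene-γ-butyrolactone and acylated at O8 with (E)-4-hydroxy-3-methylbut-2-enoic acid. The ring holds two trisubstituted alkenes of opposite ring geometry: C1=C10 is ring-cis and C4=C5 is ring-trans with hydroxymethyl C15. Closing a ten-membered ring is costly in entropy and strain, and an olefin-forming closure would leave one of these geometries to chance, so both should be fixed before or by the closing event. The three stereocentres C6, C7 and C8 are contiguous and all-syn along the C5–C9 chain. C7 and C8 can be set together by a syn-aldol, and C6 can be added to the resulting C6 aldehyde under catalyst control that the Felkin preference of the C7 centre supports. The α-methylene lactone is a Michael acceptor, the 1(10),4-diene can cyclise across the ring in acid, and the side-chain ester tolerates neither hydride nor enolate chemistry, so these three features belong at the end. The enabling feature is that C15 and O6 lie cis across C4=C5. The five atoms C15, C4, C5, C6 and O6 can therefore be held in a temporary butenolide that locks the alkene geometry and offers C4 as an iodoalkene. C3 is a plain CH2 next to CH2 (C2), so it can be delivered as the boron end of a hydroborated terminal alkene.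

## Retrosynthesis

**Ester at O8 and the two primary hydroxyls.** The O8–acyl bond of 43 is cut last, giving alcohol 37 and acid 40 through the bis-silyl ether 42. The acyl group would not survive the hydride and enolate steps, and the acid needs its own hydroxyl masked, so one fluoride step can free O15 and the side-chain hydroxyl together. Acid 40 comes from silyloxyacetone 38 through ester 39 by a Horner–Wadsworth–Emmons reaction, which sets the E geometry outside the macrocycle.

**Methylene C13 and the O8 protecting group.** The C11=C13 bond of 37 is traced through PMB ether 36 and Mannich base 34 to the saturated lactone 32. Adding C13 after ring formation keeps the Michael acceptor away from organometallic steps. The PMB group on O8 is removed oxidatively, which avoids acid on the diene.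

**The 12,6-lactone.** The O6–C12 bond of 32 is cut back through lactol 31 to hydroxy acetal 30, its unsilylated diol 29 and the bridged lactone 28. C12 travels as a dimethyl acetal, which is inert to organolithium, tin, borane and hydride reagents. O8 is blocked, so only O6 can close onto C12. The forward steps must free O6 and C15 from 28 by reduction and then tell the primary C15 hydroxyl from the secondary C6 hydroxyl.

**Key cut, C3–C4.** Bridged lactone 28 is opened at C3–C4 to iodobutenolide 26, which reacts through alkylborane 27.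
- Against C2–C3: that bond is sp3–sp3 and has no comparably reliable closure.
- Against an olefination at C1=C10 or C4=C5: that would leave a trisubstituted alkene geometry to the ring.
- Against C5–C6: a closure there would create C6 during macrocyclisation.
- The precursor 26 is acyclic, carries all three stereocentres and both alkene geometries, and the closure makes no stereocentre.
- The forward step needs hydroboration of the terminal alkene only and ring closure in preference to oligomerisation.

**The iodobutenolide.** Compound 26 is cut at C4–I, O6–C15 and C5–C6, giving stannylbutenolide 25, hydroxy ynoate 24, aldehyde 21 and ethyl propiolate 22. Propiolate supplies C15, C4 and C5 in one step. Syn-hydrostannation is preferred to semihydrogenation because the ynoate reacts with tin hydride far faster than the diene does, and the tin marks C4 for iodine. The forward addition to 21 must set C6.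

**C9–C10.** Aldehyde 21 is traced through alcohol 20, PMB ether 19 and alcohol 18 to epoxide 11 and dienyllithium 17, made from iododiene 16. Cutting here avoids a β,γ-unsaturated dienal in the aldol and moves the C1=C10 geometry onto a five-carbon fragment. Iododiene 16 comes from but-2-yn-1-ol 12 by hydroalumination–iodination (via 13 to 14), oxidation to 15 and methylenation. Opening the epoxide at C9 leaves the C8 configuration untouched.

**C7–C8.** Epoxide 11 is traced through silyl chlorohydrin 10 and chlorodiol 9 to aldol adduct 8, which is cut at C7–C8 into imide 5 (via boron enolate 7) and chloroacetaldehyde 6. One syn-aldol sets C7 and C8, and the chloride is the handle for the epoxide. Imide 5 comes from acid 2 and oxazolidinone 3 through mixed anhydride 4, and 2 comes from ester 1.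

## Roads not taken

**Alternative 1: Still–Wittig ring contraction.** The cut is C7–C8. The forward key step treats the thirteen-membered stannyl ether A2, in which O8 is bound to C13 and C8 carries Bu3Sn, with n-BuLi. The C8 carbanion attacks C7 as the O8–C13 bond breaks, giving ten-membered alcohol A1.
- Merits: it forms C7–C8, reveals the C11=C13 methylene and frees O8 in one step, so the end-game needs no separate methylenation or O8 deprotection. A thirteen-membered ether is also easier to close than a ten-membered carbocycle.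
- Weak points: both C7 and C8 are created during the contraction, and their sense depends on the conformation of a large ring and on the configuration of the stannane carbon. A [1,2]-shift can compete. Ether A2 must already hold both ring alkenes and still needs a macro-etherification. C12 must later be oxidised to the lactone in the presence of two allylic silyl ethers.
- Comparison: this road is better in end-game step economy. Against that, the chosen plan sets C7 and C8 by an acyclic aldol and asks the ring closure for no stereocentre.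

**Alternative 2: photochemical opening of a cis-fused decalin diene.** The retrosynthetic move joins C5 to C10, leading to the cis-fused 1,3-diene lactone A4. Irradiation at 254 nm at low temperature would open the C5–C10 bond in a conrotatory sense to give triene lactone A3.
- Merits: this is the shortest way to the ring. The decalin holds C6, C7 and C8 on a rigid frame, and the step needs no metal and no dilution.
- Weak points: the opening is reversible and ends in a photostationary mixture. The two conrotatory senses give opposite pairs of geometries at C1=C10 and C4=C5, and the substrate gives no clear bias. Triene A3 has an extra C2=C3 alkene that must be reduced selectively within a conjugated triene. The triene is prone to thermal reclosure.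
- Comparison: this road is better in step count to the ring. Against that, the chosen plan fixes both geometries by construction and has no extra alkene to remove.

**Alternative 3: Ramberg–Bäcklund contraction.** The cut is the C1=C10 double bond, traced to the eleven-membered sulfone A6 with sulfur between C1 and C10. KOH on alumina with CBr2F2 in t-BuOH would halogenate next to sulfur, close the episulfone and expel SO2 to give diene A5.
- Merits: the eleven-membered ring closes by C–S bond formation, which is easier than C–C closure. A5 already carries C13, as the α-methylene lactol methyl ether.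
- Weak points: the ring-cis geometry of a trisubstituted C1=C10 alkene is decided by the contraction and may come out as a mixture. Halogenation has to choose between C1 and the tertiary C10. The strongly basic medium meets an allylic C6 acetal oxygen and a base-sensitive ring.
- Comparison: this road is as good or better in ring-closure ease and in having C13 early. Against that, the chosen plan sets the C1=C10 geometry by alkyne hydroalumination before any ring exists.

Key step: step 15

## Route

Assumption: the (R,R)-enantiomer of ProPhenol is taken to deliver the alkynylzinc to the Re face of aldehyde 21; if its sense is the reverse, the (S,S)-ligand is used.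
Assumption: chloroacetaldehyde 6 is used as the freshly dried and distilled monomer.

Step 1
Reactants: 1 methyl 4,4-dimethoxybutanoate
Product: 2 4,4-dimethoxybutanoic acid
Conditions: LiOH·H2O, THF/H2O, 0 °C → rt; then 1 M HCl to pH 4, 0 °C, EtOAc
Reagents that add atoms: lithium hydroxide, [Li+].[OH-]
Why: Ester saponification; the dimethyl acetal is stable to base and should survive the brief cold acidification to pH 4.

Step 2
Reactants: 2 4,4-dimethoxybutanoic acid; 3 (R)-4-benzyloxazolidin-2-one
Product: 5 (R)-4-benzyl-3-(4,4-dimethoxybutanoyl)oxazolidin-2-one, via mixed pivalic anhydride 4 (not isolated)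
Conditions: t-BuCOCl, Et3N, THF, −20 °C; then LiCl, 3, −20 °C → rt
Reagents that add atoms: none
Why: N-Acylation of the oxazolidinone through the mixed anhydride, which is attacked at its less hindered carbonyl; the conditions are non-acidic and spare the acetal.

Step 3
Reactants: 5 (R)-4-benzyl-3-(4,4-dimethoxybutanoyl)oxazolidin-2-one; 6 chloroacetaldehyde
Product: 8 (R)-4-benzyl-3-[(2R,3R)-4-chloro-2-(2,2-dimethoxyethyl)-3-hydroxybutanoyl]oxazolidin-2-one, via dibutylboron Z-enolate 7 (not isolated)
Conditions: n-Bu2BOTf, i-Pr2NEt, CH2Cl2, −78 → 0 °C; 6, −78 → 0 °C; then pH 7 buffer, MeOH, 30% H2O2, 0 °C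
Reagents that add atoms: none
Why: Evans syn-aldol; the Z-boron enolate reacts through a chair transition state on the face away from the benzyl group, which sets C7 (R) and C8 with O8 syn to C11.

Step 4
Reactants: 8 (R)-4-benzyl-3-[(2R,3R)-4-chloro-2-(2,2-dimethoxyethyl)-3-hydroxybutanoyl]oxazolidin-2-one
Product: 9 (2S,3R)-4-chloro-2-(2,2-dimethoxyethyl)butane-1,3-diol
Conditions: LiBH4, MeOH (1 equiv), THF, 0 °C
Reagents that add atoms: none
Why: Reductive removal of the auxiliary by LiBH4; the alkyl chloride and the acetal are inert, and neither stereocentre is touched.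

Step 5
Reactants: 9 (2S,3R)-4-chloro-2-(2,2-dimethoxyethyl)butane-1,3-diol
Product: 11 tert-butyl{(2S)-4,4-dimethoxy-2-[(2R)-oxiran-2-yl]butoxy}diphenylsilane, via silylated chlorohydrin 10 (not isolated)
Conditions: TBDPSCl, imidazole, DMF, 0 °C; then K2CO3, MeOH, rt
Reagents that add atoms: tert-butylchlorodiphenylsilane, CC(C)(C)[Si](Cl)(c1ccccc1)c1ccccc1
Why: Selective silylation of the primary hydroxyl followed by intramolecular Williamson closure of the chlorohydrin at C9; silylating first blocks tetrahydrofuran formation by O6, and C8 keeps its configuration because the substitution is at C9.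

Step 6
Reactants: 12 but-2-yn-1-ol
Product: 14 (Z)-3-iodobut-2-en-1-ol, via cyclic alkenylaluminate 13 (not isolated)
Conditions: NaAlH2(OCH2CH2OMe)2, THF, 0 °C → rt; then I2, THF, −78 → 0 °C
Reagents that add atoms: iodine, II
Why: Alkoxide-directed trans-hydroalumination places aluminium on the carbon remote from oxygen, and iodinolysis with retention gives the Z-iodoalkene that carries the later C1=C10 geometry.

Step 7
Reactants: 14 (Z)-3-iodobut-2-en-1-ol
Product: 15 (Z)-3-iodobut-2-enal
Conditions: MnO2, CH2Cl2, rt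
Reagents that add atoms: none
Why: Allylic oxidation on MnO2 under neutral conditions, which should keep the Z geometry of the β-iodoenal.

Step 8
Reactants: 15 (Z)-3-iodobut-2-enal
Product: 16 (3Z)-4-iodopenta-1,3-diene
Conditions: Ph3PCH3Br, KOt-Bu, THF, 0 °C; then 15, −78 → 0 °C; kept as a solution in Et2O/pentane
Reagents that add atoms: methyltriphenylphosphonium bromide, C[P+](c1ccccc1)(c1ccccc1)c1ccccc1.[Br-]
Why: Wittig methylenation of the aldehyde adds C3; the trisubstituted alkene is not involved and stays Z.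

Step 9
Reactants: 16 (3Z)-4-iodopenta-1,3-diene; 11 tert-butyl{(2S)-4,4-dimethoxy-2-[(2R)-oxiran-2-yl]butoxy}diphenylsilane
Product: 18 (3S,4S,6Z)-3-{[(tert-butyldiphenylsilyl)oxy]methyl}-1,1-dimethoxy-6-methylnona-6,8-dien-4-ol, via dienyllithium 17 (not isolated)
Conditions: 16, t-BuLi (2 equiv per iodide), Et2O, −78 °C; then 11, BF3·OEt2, THF, −78 °C
Reagents that add atoms: none
Why: Iodine–lithium exchange with retention, then BF3-assisted SN2 opening of the terminal epoxide at C9 by the alkenyllithium; this forms C9–C10 with the Z geometry intact and leaves C8 unchanged.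

Step 10
Reactants: 18 (3S,4S,6Z)-3-{[(tert-butyldiphenylsilyl)oxy]methyl}-1,1-dimethoxy-6-methylnona-6,8-dien-4-ol
Product: 19 tert-butyl{[(2S,3S,5Z)-2-(2,2-dimethoxyethyl)-3-[(4-methoxybenzyl)oxy]-5-methylocta-5,7-dien-1-yl]oxy}diphenylsilane
Conditions: NaH, 4-methoxybenzyl chloride, Bu4NI (cat.), DMF, 0 °C → rt
Reagents that add atoms: 4-methoxybenzyl chloride, COc1ccc(CCl)cc1
Why: Williamson etherification under basic conditions, chosen because acid-catalysed imidate methods could make O8 cyclise onto the C12 acetal; the bulky TBDPS group on the primary oxygen resists 1,3-migration.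

Step 11
Reactants: 19 tert-butyl{[(2S,3S,5Z)-2-(2,2-dimethoxyethyl)-3-[(4-methoxybenzyl)oxy]-5-methylocta-5,7-dien-1-yl]oxy}diphenylsilane
Product: 20 (2S,3S,5Z)-2-(2,2-dimethoxyethyl)-3-[(4-methoxybenzyl)oxy]-5-methylocta-5,7-dien-1-ol
Conditions: Bu4NF, THF, 0 °C → rt
Reagents that add atoms: none
Why: Fluoride cleavage of the silyl ether; no other group in 19 is sensitive to fluoride or mild base.

Step 12
Reactants: 20 (2S,3S,5Z)-2-(2,2-dimethoxyethyl)-3-[(4-methoxybenzyl)oxy]-5-methylocta-5,7-dien-1-ol
Product: 21 (2R,3S,5Z)-2-(2,2-dimethoxyethyl)-3-[(4-methoxybenzyl)oxy]-5-methylocta-5,7-dienal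
Conditions: Dess–Martin periodinane, NaHCO3, CH2Cl2, 0 °C → rt; used at once
Reagents that add atoms: none
Why: Buffered Dess–Martin oxidation gives the α-branched aldehyde without acid or base strong enough to epimerise C7 or disturb the acetal.

Step 13
Reactants: 21 (2R,3S,5Z)-2-(2,2-dimethoxyethyl)-3-[(4-methoxybenzyl)oxy]-5-methylocta-5,7-dienal; 22 ethyl propiolate
Product: 24 ethyl (4S,5S,6S,8Z)-5-(2,2-dimethoxyethyl)-4-hydroxy-6-[(4-methoxybenzyl)oxy]-8-methylundeca-8,10-dien-2-ynoate, via methylzinc alkynylide 23 (not isolated)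
Conditions: 22 (3 equiv), Me2Zn (3 equiv), (R,R)-ProPhenol [2,6-bis{[(R)-2-(hydroxydiphenylmethyl)pyrrolidin-1-yl]methyl}-4-methylphenol] (20 mol%), Ph3P=O (40 mol%), toluene, 0 °C; then 21, 0–4 °C
Reagents that add atoms: none
Why: Zinc–ProPhenol asymmetric alkynylation; the dinuclear zinc complex delivers the alkynyl group to the Re face of the aldehyde and sets C6 (4S in 24), and this is also the Felkin–Anh face of the C7-branched aldehyde, so ligand and substrate should reinforce.

Step 14
Reactants: 24 ethyl (4S,5S,6S,8Z)-5-(2,2-dimethoxyethyl)-4-hydroxy-6-[(4-methoxybenzyl)oxy]-8-methylundeca-8,10-dien-2-ynoate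
Product: 26 (5S)-5-[(3R,4S,6Z)-1,1-dimethoxy-4-[(4-methoxybenzyl)oxy]-6-methylnona-6,8-dien-3-yl]-3-iodofuran-2(5H)-one, via stannylbutenolide 25 (not isolated)
Conditions: Bu3SnH (slow addition), PdCl2(PPh3)2 (3 mol%), THF, 0 °C → rt; then I2, CH2Cl2, 0 °C
Reagents that add atoms: iodine, II
Why: Palladium-catalysed syn-hydrostannation of the ynoate puts tin α to the ester and hydrogen on C5 on the same side, so the ester and the C6 hydroxyl are cis and lactonise in the flask; iododestannylation with retention then gives the 3-iodobutenolide, and the electron-poor alkyne should react well before the diene.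

Step 15
Reactants: 26 (5S)-5-[(3R,4S,6Z)-1,1-dimethoxy-4-[(4-methoxybenzyl)oxy]-6-methylnona-6,8-dien-3-yl]-3-iodofuran-2(5H)-one
Product: 28 (4Z,7S,8R,9R)-8-(2,2-dimethoxyethyl)-7-[(4-methoxybenzyl)oxy]-5-methyl-10-oxabicyclo[7.2.1]dodeca-1(12),4-dien-11-one, via B-alkyl-9-BBN borane 27 (not isolated)
Conditions: 9-BBN (0.5 M in THF, 1.5 equiv), THF, 0 °C → rt; then slow addition over about 10 h to PdCl2(dppf) (20 mol%), AsPh3 (40 mol%), Cs2CO3 (3 equiv), DMF/THF/H2O, rt → 45 °C, final concentration about 2 mM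
Reagents that add atoms: none
Why: Hydroboration and intramolecular B-alkyl Suzuki–Miyaura coupling: 9-BBN adds anti-Markovnikov to the only monosubstituted alkene (C2=C3) and leaves the trisubstituted C1=C10 alkene, the iodoalkene and the lactone untouched, giving borane 27 with boron on C3. Zerovalent palladium formed from PdCl2(dppf) inserts into the C4–I bond with retention, the carbonate-activated borate transfers the C3 alkyl group, and reductive elimination from an eleven-membered alkyl(alkenyl)palladacycle forms C3–C4 and closes the ten-membered carbocycle. The closest known reaction types are the hydroboration/B-alkyl Suzuki closure of medium and large rings and the Suzuki coupling of 3-halobutenolides. No stereocentre is made; the ring-trans C4=C5 geometry is dictated by the five-membered lactone, in which C15 and O6 must be cis, and the C1=C10 geometry is carried in from 16. Ring closure over oligomerisation is secured by slow addition into dilute catalyst and by two rigid turns, the butenolide and the Z-alkene, that hold C3 near C4. AsPh3 speeds transmetallation so that coupling can run near room temperature, which limits carbonate-induced deprotonation of the butenolide at C6. The Z-configured diene cannot easily reach an s-cis conformation, so an intramolecular Diels–Alder reaction with the butenolide should not compete during hydroboration.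

Step 16
Reactants: 28 (4Z,7S,8R,9R)-8-(2,2-dimethoxyethyl)-7-[(4-methoxybenzyl)oxy]-5-methyl-10-oxabicyclo[7.2.1]dodeca-1(12),4-dien-11-one
Product: 29 (1R,2Z,6Z,9S,10S)-10-(2,2-dimethoxyethyl)-3-(hydroxymethyl)-9-[(4-methoxybenzyl)oxy]-7-methylcyclodeca-2,6-dien-1-ol
Conditions: i-Bu2AlH (4 equiv), CH2Cl2, −78 → −20 °C; aqueous Rochelle salt
Reagents that add atoms: none
Why: 1,2-Reduction of the unsaturated lactone through its lactol to the 2-ene-1,4-diol; this opens the temporary bridge to give C15 as CH2OH and O6 as the free hydroxyl with the C4=C5 geometry retained, and acetal, PMB ether and the other alkene are inert.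

Step 17
Reactants: 29 (1R,2Z,6Z,9S,10S)-10-(2,2-dimethoxyethyl)-3-(hydroxymethyl)-9-[(4-methoxybenzyl)oxy]-7-methylcyclodeca-2,6-dien-1-ol
Product: 30 (1R,2Z,6Z,9S,10S)-3-{[(tert-butyldimethylsilyl)oxy]methyl}-10-(2,2-dimethoxyethyl)-9-[(4-methoxybenzyl)oxy]-7-methylcyclodeca-2,6-dien-1-ol
Conditions: TBSCl (1.05 equiv), imidazole, CH2Cl2, −20 → 0 °C
Reagents that add atoms: tert-butylchlorodimethylsilane, CC(C)(C)[Si](C)(C)Cl
Why: Silylation of the primary allylic hydroxyl in preference to the hindered secondary C6 hydroxyl flanked by the branched C7.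

Step 18
Reactants: 30 (1R,2Z,6Z,9S,10S)-3-{[(tert-butyldimethylsilyl)oxy]methyl}-10-(2,2-dimethoxyethyl)-9-[(4-methoxybenzyl)oxy]-7-methylcyclodeca-2,6-dien-1-ol
Product: 31 (3aR,4S,6Z,10Z,11aR)-10-{[(tert-butyldimethylsilyl)oxy]methyl}-4-[(4-methoxybenzyl)oxy]-6-methyl-2,3,3a,4,5,8,9,11a-octahydrocyclodeca[b]furan-2-ol (both C2 epimers)
Conditions: PPTS (cat.), acetone/H2O, rt
Reagents that add atoms: water, O
Why: Acid-catalysed acetal exchange and hydrolysis: the C6 hydroxyl captures the C12 oxocarbenium ion in a five-membered ring and water gives the lactol; O8 is blocked, so only the 12,6-ring can form, and the weak acid should spare the TBS ether and the diene.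

Step 19
Reactants: 31 (3aR,4S,6Z,10Z,11aR)-10-{[(tert-butyldimethylsilyl)oxy]methyl}-4-[(4-methoxybenzyl)oxy]-6-methyl-2,3,3a,4,5,8,9,11a-octahydrocyclodeca[b]furan-2-ol
Product: 32 (3aR,4S,6Z,10Z,11aR)-10-{[(tert-butyldimethylsilyl)oxy]methyl}-4-[(4-methoxybenzyl)oxy]-6-methyl-3a,4,5,8,9,11a-hexahydrocyclodeca[b]furan-2(3H)-one
Conditions: Pr4N[RuO4] (5 mol%), N-methylmorpholine N-oxide, 4 Å MS, CH2Cl2, rt
Reagents that add atoms: none
Why: Perruthenate oxidation of the lactol to the lactone under neutral conditions; alkenes, silyl ether and PMB ether are not oxidised.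

Step 20
Reactants: 32 (3aR,4S,6Z,10Z,11aR)-10-{[(tert-butyldimethylsilyl)oxy]methyl}-4-[(4-methoxybenzyl)oxy]-6-methyl-3a,4,5,8,9,11a-hexahydrocyclodeca[b]furan-2(3H)-one
Product: 34 (3aR,4S,6Z,10Z,11aR)-10-{[(tert-butyldimethylsilyl)oxy]methyl}-3-[(dimethylamino)methyl]-4-[(4-methoxybenzyl)oxy]-6-methyl-3a,4,5,8,9,11a-hexahydrocyclodeca[b]furan-2(3H)-one (C3 epimers), via lithium enolate 33 (not isolated)
Conditions: LiN(SiMe3)2, THF, −78 °C; then CH2=NMe2+ I−, −78 °C → rt
Reagents that add atoms: N,N-dimethylmethaniminium iodide, C=[N+](C)C.[I-]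
Why: Mannich aminomethylation of the kinetic lactone enolate; the enolate has no β-leaving group, and the C11 configuration is irrelevant because it is removed in step 21.

Step 21
Reactants: 34 (3aR,4S,6Z,10Z,11aR)-10-{[(tert-butyldimethylsilyl)oxy]methyl}-3-[(dimethylamino)methyl]-4-[(4-methoxybenzyl)oxy]-6-methyl-3a,4,5,8,9,11a-hexahydrocyclodeca[b]furan-2(3H)-one
Product: 36 (3aR,4S,6Z,10Z,11aR)-10-{[(tert-butyldimethylsilyl)oxy]methyl}-4-[(4-methoxybenzyl)oxy]-6-methyl-3-methylidene-3a,4,5,8,9,11a-hexahydrocyclodeca[b]furan-2(3H)-one, via trimethylammonium iodide 35 (not isolated)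
Conditions: MeI, MeOH, rt; evaporate; then sat. aq. NaHCO3, CH2Cl2, rt
Reagents that add atoms: none
Why: Quaternisation of the amine and mild base-induced β-elimination (Hofmann type) give the exocyclic methylene; bicarbonate is too weak to epimerise C7 or add to the product.

Step 22
Reactants: 36 (3aR,4S,6Z,10Z,11aR)-10-{[(tert-butyldimethylsilyl)oxy]methyl}-4-[(4-methoxybenzyl)oxy]-6-methyl-3-methylidene-3a,4,5,8,9,11a-hexahydrocyclodeca[b]furan-2(3H)-one
Product: 37 (3aR,4S,6Z,10Z,11aR)-10-{[(tert-butyldimethylsilyl)oxy]methyl}-4-hydroxy-6-methyl-3-methylidene-3a,4,5,8,9,11a-hexahydrocyclodeca[b]furan-2(3H)-one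
Conditions: DDQ, CH2Cl2/pH 7 phosphate buffer, 0 °C
Reagents that add atoms: none
Why: Oxidative PMB cleavage through the benzylic oxocarbenium ion under buffered, non-acidic conditions that the diene, the silyl ether and the methylene lactone tolerate.

Step 23
Reactants: 38 1-[(tert-butyldimethylsilyl)oxy]propan-2-one
Product: 39 ethyl (2E)-4-[(tert-butyldimethylsilyl)oxy]-3-methylbut-2-enoate
Conditions: (EtO)2P(O)CH2CO2Et, NaH, THF, 0 °C; then 38, 0 °C → rt; E isomer separated by chromatography
Reagents that add atoms: triethyl phosphonoacetate, CCOC(=O)CP(=O)(OCC)OCC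
Why: Horner–Wadsworth–Emmons olefination of the ketone; the larger silyloxymethyl group is expected to sit trans to the ester, and any Z isomer is removed.

Step 24
Reactants: 39 ethyl (2E)-4-[(tert-butyldimethylsilyl)oxy]-3-methylbut-2-enoate
Product: 40 (2E)-4-[(tert-butyldimethylsilyl)oxy]-3-methylbut-2-enoic acid
Conditions: LiOH·H2O, THF/MeOH/H2O, rt; then 1 M HCl to pH 4, 0 °C
Reagents that add atoms: lithium hydroxide, [Li+].[OH-]
Why: Ester saponification; the primary TBS ether is stable to aqueous LiOH at room temperature and to a brief cold acidification.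

Step 25
Reactants: 40 (2E)-4-[(tert-butyldimethylsilyl)oxy]-3-methylbut-2-enoic acid; 37 (3aR,4S,6Z,10Z,11aR)-10-{[(tert-butyldimethylsilyl)oxy]methyl}-4-hydroxy-6-methyl-3-methylidene-3a,4,5,8,9,11a-hexahydrocyclodeca[b]furan-2(3H)-one
Product: 42 (3aR,4S,6Z,10Z,11aR)-10-{[(tert-butyldimethylsilyl)oxy]methyl}-6-methyl-3-methylidene-2-oxo-2,3,3a,4,5,8,9,11a-octahydrocyclodeca[b]furan-4-yl (2E)-4-[(tert-butyldimethylsilyl)oxy]-3-methylbut-2-enoate, via mixed trichlorobenzoic anhydride 41 (not isolated)
Conditions: 40, 2,4,6-trichlorobenzoyl chloride, Et3N, toluene, rt; then 37, DMAP, toluene, rt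
Reagents that add atoms: none
Why: Yamaguchi esterification; the acylpyridinium formed from the mixed anhydride acylates the hindered secondary C8 hydroxyl with retention at C8, and the absence of strong base should keep the enoate E and conjugated.

Step 26
Reactants: 42 (3aR,4S,6Z,10Z,11aR)-10-{[(tert-butyldimethylsilyl)oxy]methyl}-6-methyl-3-methylidene-2-oxo-2,3,3a,4,5,8,9,11a-octahydrocyclodeca[b]furan-4-yl (2E)-4-[(tert-butyldimethylsilyl)oxy]-3-methylbut-2-enoate
Product: 43 (3aR,4S,6Z,10Z,11aR)-10-(hydroxymethyl)-6-methyl-3-methylidene-2-oxo-2,3,3a,4,5,8,9,11a-octahydrocyclodeca[b]furan-4-yl (2E)-4-hydroxy-3-methylbut-2-enoate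
Conditions: HF·pyridine, pyridine, THF, 0 °C → rt
Reagents that add atoms: none
Why: Buffered fluoride cleavage of both primary TBS ethers in one operation; the conditions are neither basic enough to add to the methylene lactone or cleave the ester nor acidic enough to cyclise the diene.

## Compound list

1 | methyl 4,4-dimethoxybutanoate | COC(OC)CCC(=O)OC | starting material
2 | 4,4-dimethoxybutanoic acid | COC(OC)CCC(=O)O | intermediate
3 | (R)-4-benzyloxazolidin-2-one | O=C1N[C@H](Cc2ccccc2)CO1 | starting material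
4 | 4,4-dimethoxybutanoic pivalic anhydride | COC(OC)CCC(=O)OC(=O)C(C)(C)C | intermediate
5 | (R)-4-benzyl-3-(4,4-dimethoxybutanoyl)oxazolidin-2-one | COC(OC)CCC(=O)N1[C@H](Cc2ccccc2)COC1=O | intermediate
6 | chloroacetaldehyde | O=CCCl | starting material
7 | (Z)-dibutylboron enolate of 5 | COC(OC)C/C=C(\OB(CCCC)CCCC)N1[C@H](Cc2ccccc2)COC1=O | intermediate
8 | (R)-4-benzyl-3-[(2R,3R)-4-chloro-2-(2,2-dimethoxyethyl)-3-hydroxybutanoyl]oxazolidin-2-one | COC(OC)C[C@H]([C@@H](O)CCl)C(=O)N1[C@H](Cc2ccccc2)COC1=O | intermediate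
9 | (2S,3R)-4-chloro-2-(2,2-dimethoxyethyl)butane-1,3-diol | COC(OC)C[C@H]([C@@H](O)CCl)CO | intermediate
10 | (2R,3S)-4-[(tert-butyldiphenylsilyl)oxy]-1-chloro-3-(2,2-dimethoxyethyl)butan-2-ol | COC(OC)C[C@H]([C@@H](O)CCl)CO[Si](c1ccccc1)(c2ccccc2)C(C)(C)C | intermediate
11 | tert-butyl{(2S)-4,4-dimethoxy-2-[(2R)-oxiran-2-yl]butoxy}diphenylsilane | COC(OC)C[C@H]([C@@H]1CO1)CO[Si](c2ccccc2)(c3ccccc3)C(C)(C)C | intermediate
12 | but-2-yn-1-ol | CC#CCO | starting material
13 | sodium 2,2-bis(2-methoxyethoxy)-3-methyl-2,5-dihydro-1,2-oxaaluminol-2-uide | [Na+].CC1=CCO[Al-]1(OCCOC)OCCOC | intermediate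
14 | (Z)-3-iodobut-2-en-1-ol | C/C(I)=C/CO | intermediate
15 | (Z)-3-iodobut-2-enal | C/C(I)=C/C=O | intermediate
16 | (3Z)-4-iodopenta-1,3-diene | C/C(I)=C/C=C | intermediate
17 | [(2E)-penta-2,4-dien-2-yl]lithium | [Li]/C(C)=C\C=C | intermediate
18 | (3S,4S,6Z)-3-{[(tert-butyldiphenylsilyl)oxy]methyl}-1,1-dimethoxy-6-methylnona-6,8-dien-4-ol | COC(OC)C[C@@H](CO[Si](c1ccccc1)(c2ccccc2)C(C)(C)C)[C@@H](O)C/C(C)=C\C=C | intermediate
19 | tert-butyl{[(2S,3S,5Z)-2-(2,2-dimethoxyethyl)-3-[(4-methoxybenzyl)oxy]-5-methylocta-5,7-dien-1-yl]oxy}diphenylsilane | COC(OC)C[C@@H](CO[Si](c1ccccc1)(c2ccccc2)C(C)(C)C)[C@@H](OCc3ccc(OC)cc3)C/C(C)=C\C=C | intermediate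
20 | (2S,3S,5Z)-2-(2,2-dimethoxyethyl)-3-[(4-methoxybenzyl)oxy]-5-methylocta-5,7-dien-1-ol | COC(OC)C[C@@H](CO)[C@@H](OCc1ccc(OC)cc1)C/C(C)=C\C=C | intermediate
21 | (2R,3S,5Z)-2-(2,2-dimethoxyethyl)-3-[(4-methoxybenzyl)oxy]-5-methylocta-5,7-dienal | COC(OC)C[C@@H](C=O)[C@@H](OCc1ccc(OC)cc1)C/C(C)=C\C=C | intermediate
22 | ethyl propiolate | C#CC(=O)OCC | starting material
23 | ethyl 3-(methylzincio)prop-2-ynoate | CCOC(=O)C#C[Zn]C | intermediate
24 | ethyl (4S,5S,6S,8Z)-5-(2,2-dimethoxyethyl)-4-hydroxy-6-[(4-methoxybenzyl)oxy]-8-methylundeca-8,10-dien-2-ynoate | COC(OC)C[C@@H]([C@H](O)C#CC(=O)OCC)[C@@H](OCc1ccc(OC)cc1)C/C(C)=C\C=C | intermediate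
25 | (5S)-5-[(3R,4S,6Z)-1,1-dimethoxy-4-[(4-methoxybenzyl)oxy]-6-methylnona-6,8-dien-3-yl]-3-(tributylstannyl)furan-2(5H)-one | COC(OC)C[C@@H]([C@H]1C=C([Sn](CCCC)(CCCC)CCCC)C(=O)O1)[C@@H](OCc2ccc(OC)cc2)C/C(C)=C\C=C | intermediate
26 | (5S)-5-[(3R,4S,6Z)-1,1-dimethoxy-4-[(4-methoxybenzyl)oxy]-6-methylnona-6,8-dien-3-yl]-3-iodofuran-2(5H)-one | COC(OC)C[C@@H]([C@H]1C=C(I)C(=O)O1)[C@@H](OCc2ccc(OC)cc2)C/C(C)=C\C=C | intermediate
27 | (5S)-5-[(3R,4S,6Z)-9-(9-borabicyclo[3.3.1]nonan-9-yl)-1,1-dimethoxy-4-[(4-methoxybenzyl)oxy]-6-methylnon-6-en-3-yl]-3-iodofuran-2(5H)-one | COC(OC)C[C@@H]([C@H]1C=C(I)C(=O)O1)[C@@H](OCc2ccc(OC)cc2)C/C(C)=C\CCB3C4CCCC3CCC4 | intermediate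
28 | (4Z,7S,8R,9R)-8-(2,2-dimethoxyethyl)-7-[(4-methoxybenzyl)oxy]-5-methyl-10-oxabicyclo[7.2.1]dodeca-1(12),4-dien-11-one | COC(OC)C[C@H]1[C@H]2C=C(C(=O)O2)CC/C=C(/C)C[C@@H]1OCc3ccc(OC)cc3 | intermediate
29 | (1R,2Z,6Z,9S,10S)-10-(2,2-dimethoxyethyl)-3-(hydroxymethyl)-9-[(4-methoxybenzyl)oxy]-7-methylcyclodeca-2,6-dien-1-ol | COC(OC)C[C@H]1[C@H](O)/C=C(\CO)CC/C=C(/C)C[C@@H]1OCc2ccc(OC)cc2 | intermediate
30 | (1R,2Z,6Z,9S,10S)-3-{[(tert-butyldimethylsilyl)oxy]methyl}-10-(2,2-dimethoxyethyl)-9-[(4-methoxybenzyl)oxy]-7-methylcyclodeca-2,6-dien-1-ol | COC(OC)C[C@H]1[C@H](O)/C=C(\CO[Si](C)(C)C(C)(C)C)CC/C=C(/C)C[C@@H]1OCc2ccc(OC)cc2 | intermediate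
31 | (3aR,4S,6Z,10Z,11aR)-10-{[(tert-butyldimethylsilyl)oxy]methyl}-4-[(4-methoxybenzyl)oxy]-6-methyl-2,3,3a,4,5,8,9,11a-octahydrocyclodeca[b]furan-2-ol (C2 epimers) | OC1O[C@@H]2/C=C(\CO[Si](C)(C)C(C)(C)C)CC/C=C(/C)C[C@H](OCc3ccc(OC)cc3)[C@H]2C1 | intermediate
32 | (3aR,4S,6Z,10Z,11aR)-10-{[(tert-butyldimethylsilyl)oxy]methyl}-4-[(4-methoxybenzyl)oxy]-6-methyl-3a,4,5,8,9,11a-hexahydrocyclodeca[b]furan-2(3H)-one | O=C1O[C@@H]2/C=C(\CO[Si](C)(C)C(C)(C)C)CC/C=C(/C)C[C@H](OCc3ccc(OC)cc3)[C@H]2C1 | intermediate
33 | lithium enolate of 32 | C1=C(O[Li])O[C@@H]2/C=C(\CO[Si](C)(C)C(C)(C)C)CC/C=C(/C)C[C@H](OCc3ccc(OC)cc3)[C@@H]12 | intermediate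
34 | (3aR,4S,6Z,10Z,11aR)-10-{[(tert-butyldimethylsilyl)oxy]methyl}-3-[(dimethylamino)methyl]-4-[(4-methoxybenzyl)oxy]-6-methyl-3a,4,5,8,9,11a-hexahydrocyclodeca[b]furan-2(3H)-one (C3 epimers) | CN(C)CC1C(=O)O[C@@H]2/C=C(\CO[Si](C)(C)C(C)(C)C)CC/C=C(/C)C[C@H](OCc3ccc(OC)cc3)[C@@H]12 | intermediate
35 | trimethylammonium iodide of 34 | C[N+](C)(C)CC1C(=O)O[C@@H]2/C=C(\CO[Si](C)(C)C(C)(C)C)CC/C=C(/C)C[C@H](OCc3ccc(OC)cc3)[C@@H]12.[I-] | intermediate
36 | (3aR,4S,6Z,10Z,11aR)-10-{[(tert-butyldimethylsilyl)oxy]methyl}-4-[(4-methoxybenzyl)oxy]-6-methyl-3-methylidene-3a,4,5,8,9,11a-hexahydrocyclodeca[b]furan-2(3H)-one | C=C1C(=O)O[C@@H]2/C=C(\CO[Si](C)(C)C(C)(C)C)CC/C=C(/C)C[C@H](OCc3ccc(OC)cc3)[C@@H]12 | intermediate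
37 | (3aR,4S,6Z,10Z,11aR)-10-{[(tert-butyldimethylsilyl)oxy]methyl}-4-hydroxy-6-methyl-3-methylidene-3a,4,5,8,9,11a-hexahydrocyclodeca[b]furan-2(3H)-one | C=C1C(=O)O[C@@H]2/C=C(\CO[Si](C)(C)C(C)(C)C)CC/C=C(/C)C[C@H](O)[C@@H]12 | intermediate
38 | 1-[(tert-butyldimethylsilyl)oxy]propan-2-one | CC(=O)CO[Si](C)(C)C(C)(C)C | starting material
39 | ethyl (2E)-4-[(tert-butyldimethylsilyl)oxy]-3-methylbut-2-enoate | CCOC(=O)/C=C(\C)CO[Si](C)(C)C(C)(C)C | intermediate
40 | (2E)-4-[(tert-butyldimethylsilyl)oxy]-3-methylbut-2-enoic acid | OC(=O)/C=C(\C)CO[Si](C)(C)C(C)(C)C | intermediate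
41 | (2E)-4-[(tert-butyldimethylsilyl)oxy]-3-methylbut-2-enoic 2,4,6-trichlorobenzoic anhydride | O=C(/C=C(\C)CO[Si](C)(C)C(C)(C)C)OC(=O)c1c(Cl)cc(Cl)cc1Cl | intermediate
42 | (3aR,4S,6Z,10Z,11aR)-10-{[(tert-butyldimethylsilyl)oxy]methyl}-6-methyl-3-methylidene-2-oxo-2,3,3a,4,5,8,9,11a-octahydrocyclodeca[b]furan-4-yl (2E)-4-[(tert-butyldimethylsilyl)oxy]-3-methylbut-2-enoate | C=C1C(=O)O[C@@H]2/C=C(\CO[Si](C)(C)C(C)(C)C)CC/C=C(/C)C[C@H](OC(=O)/C=C(\C)CO[Si](C)(C)C(C)(C)C)[C@@H]12 | intermediate
43 | (3aR,4S,6Z,10Z,11aR)-10-(hydroxymethyl)-6-methyl-3-methylidene-2-oxo-2,3,3a,4,5,8,9,11a-octahydrocyclodeca[b]furan-4-yl (2E)-4-hydroxy-3-methylbut-2-enoate | C=C1C(=O)O[C@@H]2/C=C(\CO)CC/C=C(/C)C[C@H](OC(=O)/C=C(\C)CO)[C@@H]12 | target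

## Step count and risk

Total: 26 steps. Longest linear sequence: 21 steps (steps 1–5, 9–22, 25 and 26). Steps 6–8 make the diene fragment and steps 23–24 the side-chain acid.

**Step 15 (key step).** Three processes are most likely to hurt it. Carbonate may deprotonate the butenolide at C6, causing epimerisation or ring opening. The strained bridged palladacycle may transmetallate slowly, so that oligomerisation or protodeboronation takes over. Some 9-BBN may be lost to reduction of the lactone.
Fallback: it sets out from 26 and returns at 29. Reduction of 26 with i-Bu2AlH would give the iodo diol F1, and t-Bu2Si(OTf)2 with 2,6-lutidine would tie its two hydroxyls into the seven-membered silylene F2. This tether is not acidic at C6 and is more flexible, yet still holds C15 and O6 cis. Hydroboration of F2 with 9-BBN would give the borane F3, which is closed under the same palladium conditions to the silylene-bridged carbocycle F4. Bu4NF then releases diol 29, and the route continues at step 17.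

**Step 13.** The likely failure is poor facial selectivity in the alkynylation of a hindered α-branched aliphatic aldehyde, together with slow conversion that allows epimerisation at C7.
Fallback: it sets out from 21 and returns at 24. Addition of the lithium acetylide of 22 (LiN(SiMe3)2, THF, −78 °C) would give the C4-epimeric hydroxy ynoates F5 without control. Dess–Martin oxidation would give the ynone F6. Corey–Bakshi–Shibata reduction with (S)-Me-CBS oxazaborolidine and catecholborane would then set C6 under reagent control, the catalyst enantiomer being chosen with the alkynyl group as the smaller substituent.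

**Step 14.** Three things may go wrong: tin hydride may add to the terminal diene or with the wrong regiochemistry on the alkyne, lactonisation may be incomplete, and iodine may add to the diene.
Fallback: it sets out from 24 and returns at 26. Semireduction of the ynoate with zinc dust activated by Cu(OAc)2 and AgNO3 in MeOH/H2O does not touch dienes. The Z-hydroxy enoate would lactonise to the butenolide F7. α-Iodination with I2 and pyridine in CH2Cl2 (conjugate addition of pyridine, iodination, elimination) then gives 26.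

**Step 9.** The volatile iododiene and its lithio derivative may be lost or oligomerise. tert-Butyllithium may add to the diene instead of exchanging. BF3 may ionise the acetal.
Fallback: it sets out from 14 and 11 and returns at 19. Alcohol 14 is silylated (TBSCl, imidazole) to the non-volatile iodide F8. Exchange with t-BuLi gives the alkenyllithium F9, which opens 11 (BF3·OEt2, −78 °C) to the alcohol F10. NaH and 4-methoxybenzyl chloride give the PMB ether F11. PPTS in MeOH removes the allylic TBS group in the presence of the TBDPS ether to give the allylic alcohol F12. MnO2 gives the Z-enal F13, and Wittig methylenation (Ph3PCH3Br, KOt-Bu) gives 19.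

## Further compounds

F1 | step 15 | (2E,4S,5S,6S,8Z)-5-(2,2-dimethoxyethyl)-2-iodo-6-[(4-methoxybenzyl)oxy]-8-methylundeca-2,8,10-triene-1,4-diol | COC(OC)C[C@@H]([C@H](O)/C=C(/I)CO)[C@@H](OCc1ccc(OC)cc1)C/C(C)=C\C=C
F2 | step 15 | (4S)-2,2-di-tert-butyl-4-[(3R,4S,6Z)-1,1-dimethoxy-4-[(4-methoxybenzyl)oxy]-6-methylnona-6,8-dien-3-yl]-6-iodo-4,7-dihydro-1,3,2-dioxasilepine | COC(OC)C[C@@H]([C@H]1C=C(I)CO[Si](C(C)(C)C)(C(C)(C)C)O1)[C@@H](OCc2ccc(OC)cc2)C/C(C)=C\C=C
F3 | step 15 | B-alkyl-9-BBN borane of F2 (boron on C3) | COC(OC)C[C@@H]([C@H]1C=C(I)CO[Si](C(C)(C)C)(C(C)(C)C)O1)[C@@H](OCc2ccc(OC)cc2)C/C(C)=C\CCB3C4CCCC3CCC4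
F4 | step 15 | ten-membered 1(10),4-diene bridged from C15 to O6 by the di-tert-butylsilylene, with 8-O-PMB and the C7 dimethoxyethyl group | COC(OC)C[C@H]1[C@H]2C=C(CO[Si](C(C)(C)C)(C(C)(C)C)O2)CC/C=C(/C)C[C@@H]1OCc3ccc(OC)cc3
F5 | step 13 | ethyl (5S,6S,8Z)-5-(2,2-dimethoxyethyl)-4-hydroxy-6-[(4-methoxybenzyl)oxy]-8-methylundeca-8,10-dien-2-ynoate (C4 epimers) | COC(OC)C[C@@H](C(O)C#CC(=O)OCC)[C@@H](OCc1ccc(OC)cc1)C/C(C)=C\C=C
F6 | step 13 | ethyl (5R,6S,8Z)-5-(2,2-dimethoxyethyl)-6-[(4-methoxybenzyl)oxy]-8-methyl-4-oxoundeca-8,10-dien-2-ynoate | COC(OC)C[C@@H](C(=O)C#CC(=O)OCC)[C@@H](OCc1ccc(OC)cc1)C/C(C)=C\C=C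
F7 | step 14 | (5R)-5-[(3R,4S,6Z)-1,1-dimethoxy-4-[(4-methoxybenzyl)oxy]-6-methylnona-6,8-dien-3-yl]furan-2(5H)-one | COC(OC)C[C@@H]([C@H]1C=CC(=O)O1)[C@@H](OCc2ccc(OC)cc2)C/C(C)=C\C=C
F8 | step 9 | tert-butyl{[(2Z)-3-iodobut-2-en-1-yl]oxy}dimethylsilane | C/C(I)=C/CO[Si](C)(C)C(C)(C)C
F9 | step 9 | {(2E)-4-[(tert-butyldimethylsilyl)oxy]but-2-en-2-yl}lithium | [Li]/C(C)=C\CO[Si](C)(C)C(C)(C)C
F10 | step 9 | (3S,4S,6Z)-8-[(tert-butyldimethylsilyl)oxy]-3-{[(tert-butyldiphenylsilyl)oxy]methyl}-1,1-dimethoxy-6-methyloct-6-en-4-ol | COC(OC)C[C@@H](CO[Si](c1ccccc1)(c2ccccc2)C(C)(C)C)[C@@H](O)C/C(C)=C\CO[Si](C)(C)C(C)(C)C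
F11 | step 9 | 4-methoxybenzyl ether of F10 at O8 | COC(OC)C[C@@H](CO[Si](c1ccccc1)(c2ccccc2)C(C)(C)C)[C@@H](OCc3ccc(OC)cc3)C/C(C)=C\CO[Si](C)(C)C(C)(C)C
F12 | step 9 | (2Z,5S,6S)-6-{[(tert-butyldiphenylsilyl)oxy]methyl}-8,8-dimethoxy-5-[(4-methoxybenzyl)oxy]-3-methyloct-2-en-1-ol | COC(OC)C[C@@H](CO[Si](c1ccccc1)(c2ccccc2)C(C)(C)C)[C@@H](OCc3ccc(OC)cc3)C/C(C)=C\CO
F13 | step 9 | (2Z,5S,6S)-6-{[(tert-butyldiphenylsilyl)oxy]methyl}-8,8-dimethoxy-5-[(4-methoxybenzyl)oxy]-3-methyloct-2-enal | COC(OC)C[C@@H](CO[Si](c1ccccc1)(c2ccccc2)C(C)(C)C)[C@@H](OCc3ccc(OC)cc3)C/C(C)=C\C=O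
A1 | alternative 1 | ten-membered C8 alcohol with the 3-(triethylsilyloxy)prop-1-en-2-yl group on C7, 6-O-triethylsilyl and 15-O-tert-butyldiphenylsilyl | C=C(CO[Si](CC)(CC)CC)[C@H]1[C@H](O[Si](CC)(CC)CC)/C=C(\CO[Si](c2ccccc2)(c2ccccc2)C(C)(C)C)CC/C=C(/C)C[C@@H]1O
A2 | alternative 1 | thirteen-membered cyclic allylic ether (O8 bound to C13, C7=C11 alkene) with tributylstannyl on C8, drawn with the C8 configuration that inverts on rearrangement | CCCC[Sn](CCCC)(CCCC)[C@@H]1OC/C(CO[Si](CC)(CC)CC)=C/[C@H](O[Si](CC)(CC)CC)/C=C(\CO[Si](c2ccccc2)(c2ccccc2)C(C)(C)C)CC/C=C(/C)C1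
A3 | alternative 2 | ten-membered 1(10),2,4-triene 12,6-lactone, 8-O-triethylsilyl and 15-O-triisopropylsilyl | C1C(=O)O[C@@H]2/C=C(\CO[Si](C(C)C)(C(C)C)C(C)C)/C=C\C=C(\C)C[C@H](O[Si](CC)(CC)CC)[C@@H]12
A4 | alternative 2 | cis-fused decalin 1,3-diene 12,6-lactone (C5–C10 bond intact, H5 and C14 cis), 8-O-triethylsilyl and 15-O-triisopropylsilyl | O=C1C[C@H]2[C@H](O1)[C@@H]3C(CO[Si](C(C)C)(C(C)C)C(C)C)=CC=C[C@]3(C)C[C@@H]2O[Si](CC)(CC)CC
A5 | alternative 3 | ten-membered 1(10),4-diene α-methylene lactol methyl ether, 8-O-PMB and 15-O-triisopropylsilyl | C=C1[C@@H](OC)O[C@@H]2/C=C(\CO[Si](C(C)C)(C(C)C)C(C)C)CC/C=C(/C)C[C@H](OCc3ccc(OC)cc3)[C@@H]12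
A6 | alternative 3 | eleven-membered cyclic sulfone with sulfur between C1 and C10 (either epimer at C10), otherwise substituted as A5 | C=C1[C@@H](OC)O[C@@H]2/C=C(\CO[Si](C(C)C)(C(C)C)C(C)C)CCCS(=O)(=O)C(C)C[C@H](OCc3ccc(OC)cc3)[C@@H]12
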